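**Retrosynthetic overview**

1. Target ⇐ tris-silyl ether ⇐ ring C enone ⇐ bridged ketal carrying ring C as an allyl β-keto ester (26): fluoride desilylation, Weitz–Scheffer epoxidation, decarboxylative dehydrogenation.
2. Key disconnection: the strategy rests on the ketal carbon, which is bonded to a ring A carbon, to the ring C chain, to the ether oxygen of the quaternary carbon and to the aryl oxygen of ring B. As an α-alkoxy α-sulfonyl benzylic carbon (23) it is first a carbanion (Michael–Dieckmann with allyl acrylate, ring C) and then an oxocarbenium ion (capture by the ring B phenol, 1,3-dioxin ring).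
3. 23 ⇐ spiro lactone 20 (lactone → lactol → sulfone, PMB removal) ⇐ ring A arylmagnesium from bromophthalate 4 + ring D epoxy ketone 17, aryl entering anti to the epoxide.
4. 17 ⇐ naphthoquinone monoketal 13 (Corey–Bakshi–Shibata reduction sets the carbinol, epoxidation anti to its silyl ether, ketal hydrolysis) ⇐ tetralone 5.
5. Ring order: ring D is functionalised first on the ring B/D tetralone, the five-membered ether ring forms at the fragment union, ring C and the dioxin ring form together in the key step, and the ring C epoxide comes last.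

Key step: step 18

Remark: ring A = chlorophenol ring of the keto half, ring B = chlorophenol ring of the carbinol half, ring C = epoxy ketone ring, ring D = epoxy carbinol ring; TBS = tert-butyldimethylsilyl, PMB = 4-methoxybenzyl.
Remark: the sulfonyl-bearing carbon of 22, 23 and 25 is drawn as one epimer (sulfonyl on the ring B side); its configuration is immaterial because this carbon is lithiated and later ionised, and lactol 21 is an epimer mixture at the lactol carbon.

**Route**

Step 1
Reactants: 1 dimethyl 3-hydroxyphthalate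
Product: 2 dimethyl 6-bromo-3-hydroxyphthalate
Conditions: N-bromosuccinimide (1.05 equiv), MeCN, 0 °C to rt
Reagents that add atoms: N-bromosuccinimide, O=C1CCC(=O)N1Br
Why: Electrophilic aromatic bromination in which the hydroxyl group is the only activator and should direct para (C6) in preference to ortho, as in the bromination of salicylates.

Step 2
Reactants: 2 dimethyl 6-bromo-3-hydroxyphthalate
Product: 3 dimethyl 6-bromo-4-chloro-3-hydroxyphthalate
Conditions: SO2Cl2 (1.1 equiv), CH2Cl2, 0 °C to rt
Reagents that add atoms: sulfuryl chloride, O=S(=O)(Cl)Cl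
Why: Electrophilic aromatic chlorination at C4, the one remaining position ortho to the hydroxyl group.

Step 3
Reactants: 3 dimethyl 6-bromo-4-chloro-3-hydroxyphthalate
Product: 4 dimethyl 6-bromo-3-(tert-butyldimethylsilyloxy)-4-chlorophthalate
Conditions: TBSCl, imidazole, DMF, rt
Reagents that add atoms: tert-butyldimethylsilyl chloride, CC(C)(C)[Si](C)(C)Cl
Why: Silyl ether formation masks the acidic phenol before the halogen–magnesium exchange and the later carbanion step.

Step 4
Reactants: 5 5,8-dimethoxy-3,4-dihydronaphthalen-1(2H)-one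
Product: 6 5,8-dihydroxy-3,4-dihydronaphthalen-1(2H)-one
Conditions: BBr3 (2.5 equiv), CH2Cl2, −78 °C to rt; then H2O
Reagents that add atoms: none
Why: Lewis acid cleavage of both aryl methyl ethers, which could not be removed at the end of the synthesis, gives the hydroquinone.

Step 5
Reactants: 6 5,8-dihydroxy-3,4-dihydronaphthalen-1(2H)-one
Product: 7 8-hydroxy-5-(4-methoxybenzyloxy)-3,4-dihydronaphthalen-1(2H)-one
Conditions: 4-methoxybenzyl chloride (1.05 equiv), K2CO3 (1.1 equiv), DMF, argon, rt
Reagents that add atoms: 4-methoxybenzyl chloride, COc1ccc(CCl)cc1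
Why: Williamson ether synthesis that should take the 5-hydroxyl group only, because the 8-hydroxyl group is held in a hydrogen bond to the ketone.

Step 6
Reactants: 7 8-hydroxy-5-(4-methoxybenzyloxy)-3,4-dihydronaphthalen-1(2H)-one
Product: 8 7-chloro-8-hydroxy-5-(4-methoxybenzyloxy)-3,4-dihydronaphthalen-1(2H)-one
Conditions: N-chlorosuccinimide (1.05 equiv), DMF, 0 °C to rt
Reagents that add atoms: N-chlorosuccinimide, O=C1CCC(=O)N1Cl
Why: Electrophilic aromatic chlorination ortho to the free phenol (C7), the stronger director, as in the halogenation of 5-alkoxysalicyl ketones ortho to the hydroxyl group.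

Step 7
Reactants: 8 7-chloro-8-hydroxy-5-(4-methoxybenzyloxy)-3,4-dihydronaphthalen-1(2H)-one
Product: 9 8-(tert-butyldimethylsilyloxy)-7-chloro-5-(4-methoxybenzyloxy)-3,4-dihydronaphthalen-1(2H)-one
Conditions: TBSOTf (1.3 equiv), 2,6-lutidine, CH2Cl2, 0 °C
Reagents that add atoms: tert-butyldimethylsilyl trifluoromethanesulfonate, CC(C)(C)[Si](C)(C)OS(=O)(=O)C(F)(F)F
Why: Silylation of the hindered, hydrogen-bonded phenol needs the silyl triflate; this oxygen must be blocked before the oxidation of step 9.

Step 8
Reactants: 9 8-(tert-butyldimethylsilyloxy)-7-chloro-5-(4-methoxybenzyloxy)-3,4-dihydronaphthalen-1(2H)-one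
Product: 11 8-(tert-butyldimethylsilyloxy)-7-chloro-5-(4-methoxybenzyloxy)naphthalen-1-ol, via 4H-naphthalen-1-one tautomer 10 (not isolated)
Conditions: Pd(OCOCF3)2 (5 mol%), 2-(dimethylamino)pyridine (10 mol%), 4-MeC6H4SO3H (20 mol%), O2 (1 atm), DMSO, 80 °C
Reagents that add atoms: none
Why: Palladium-catalysed aerobic dehydrogenation of a cyclic ketone (divalent palladium enolate, β-hydride elimination, O2 returning zerovalent palladium to the divalent state) gives enone 10, which tautomerizes to the naphthol.

Step 9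
Reactants: 11 8-(tert-butyldimethylsilyloxy)-7-chloro-5-(4-methoxybenzyloxy)naphthalen-1-ol
Product: 13 8-(tert-butyldimethylsilyloxy)-7-chloro-4,4-dimethoxy-5-(4-methoxybenzyloxy)naphthalen-1(4H)-one, via 4-methoxynaphthol 12 (not isolated)
Conditions: PhI(OAc)2 (2.2 equiv), MeOH, 0 °C
Reagents that add atoms: methanol, CO
Why: Oxidative dearomatization of the phenol by trivalent iodine with capture by methanol at the para carbon, twice in one flask, gives the para-quinone monoketal, so the former phenol carbon is the ketone and the carbon peri to the PMB ether is masked.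

Step 10
Reactants: 13 8-(tert-butyldimethylsilyloxy)-7-chloro-4,4-dimethoxy-5-(4-methoxybenzyloxy)naphthalen-1(4H)-one
Product: 14 (1R)-8-(tert-butyldimethylsilyloxy)-7-chloro-4,4-dimethoxy-5-(4-methoxybenzyloxy)-1,4-dihydronaphthalen-1-ol
Conditions: (S)-1-methyl-3,3-diphenyltetrahydro-1H,3H-pyrrolo[1,2-c][1,3,2]oxazaborole (0.2 equiv), BH3·SMe2 (0.7 equiv), THF, −30 °C; MeOH, then aq. NaHCO3
Reagents that add atoms: none
Why: Corey–Bakshi–Shibata 1,2-reduction in which the arene with its peri silyloxy group is the large substituent and the vinyl carbon the small one, so the (S)-catalyst should give the (R)-carbinol, as it does with 1-tetralone.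

Step 11
Reactants: 14 (1R)-8-(tert-butyldimethylsilyloxy)-7-chloro-4,4-dimethoxy-5-(4-methoxybenzyloxy)-1,4-dihydronaphthalen-1-ol
Product: 15 (1R)-1,8-bis(tert-butyldimethylsilyloxy)-7-chloro-4,4-dimethoxy-5-(4-methoxybenzyloxy)-1,4-dihydronaphthalene
Conditions: TBSCl, imidazole, 4-(dimethylamino)pyridine (cat.), DMF, rt
Reagents that add atoms: tert-butyldimethylsilyl chloride, CC(C)(C)[Si](C)(C)Cl
Why: Silyl ether formation under non-acidic conditions, because the allylic alcohol next to a ketal would aromatize with acid.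

Step 12
Reactants: 15 (1R)-1,8-bis(tert-butyldimethylsilyloxy)-7-chloro-4,4-dimethoxy-5-(4-methoxybenzyloxy)-1,4-dihydronaphthalene
Product: 16 2,3-epoxide of 15 with the oxirane trans to the 1-silyloxy group
Conditions: mCPBA (2 equiv), NaHCO3, CH2Cl2, 0 °C to rt
Reagents that add atoms: 3-chloroperoxybenzoic acid, O=C(OO)c1cccc(Cl)c1
Why: Prilezhaev epoxidation; peri strain with the neighbouring aryl silyl ether holds the allylic silyloxy group pseudoaxial, so the peracid should attack the opposite face and set both epoxide carbons trans to it.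

Step 13
Reactants: 16 2,3-epoxide of 15 with the oxirane trans to the 1-silyloxy group
Product: 17 ring D epoxy ketone (2,3-epoxy-4-silyloxy-1-tetralone with ring B bearing PMB ether and chlorine and silyl ether)
Conditions: 4-MeC6H4SO3H·H2O (10 mol%), acetone/H2O (10:1), rt
Reagents that add atoms: water, O
Why: Acid-catalysed hydrolysis of the benzylic dimethyl ketal frees the ketone, which can neither enolize nor aromatize because its α-carbon is an epoxide carbon.

Step 14
Reactants: 4 dimethyl 6-bromo-3-(tert-butyldimethylsilyloxy)-4-chlorophthalate; 17 ring D epoxy ketone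
Product: 20 spiro lactone joining ring A to the quaternary carbon of ring D (lactone oxygen cis to the epoxide), via arylmagnesium chloride 18 (not isolated), via chloromagnesium alkoxide 19 (not isolated)
Conditions: 4 (1.3 equiv), iPrMgCl·LiCl (1.25 equiv), THF, −30 °C; then 17, LaCl3·2LiCl (1 equiv), −30 to 0 °C, then rt; aq. NH4Cl
Reagents that add atoms: none
Why: Bromine–magnesium exchange (helped by the ortho ester), Grignard 1,2-addition to the non-enolizable ketone and lactonization of the alkoxide on the ortho ester; the aryl group should enter anti to the epoxide oxygen (Felkin–Anh, α C–O bond antiperiplanar to the nucleophile), which sets the quaternary carbon with its oxygen cis to the epoxide.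

Step 15
Reactants: 20 spiro lactone
Product: 21 lactol
Conditions: iBu2AlH (1.2 equiv), CH2Cl2, −78 °C; aq. potassium sodium tartrate
Reagents that add atoms: none
Why: Partial hydride reduction of the lactone to the lactol; the methyl ester should survive because it is flanked by two ortho substituents and twisted out of conjugation.

Step 16
Reactants: 21 lactol
Product: 22 cyclic α-sulfonyl benzylic ether with ring B PMB ether
Conditions: PhSO2H (3 equiv), CaCl2, CH2Cl2, rt
Reagents that add atoms: benzenesulfinic acid, O=S(O)c1ccccc1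
Why: Acid-promoted ionization of the lactol to the cyclic oxocarbenium ion and S-attack of sulfinate give the α-alkoxy sulfone (lactol–sulfinic acid exchange), while the PMB ether keeps the ring B oxygen from capturing the cation.

Step 17
Reactants: 22 cyclic α-sulfonyl benzylic ether with ring B PMB ether
Product: 23 cyclic α-sulfonyl benzylic ether with ring A methyl ester and free ring B phenol
Conditions: DDQ (1.5 equiv), CH2Cl2/aq. KH2PO4–K2HPO4 buffer (pH 7), 0 °C to rt
Reagents that add atoms: none
Why: Oxidative cleavage of the PMB ether (hydride abstraction, then hydrolysis) frees the ring B phenol without touching silyl ethers, epoxide or sulfone.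

Step 18
Reactants: 23 cyclic α-sulfonyl benzylic ether with ring A methyl ester and free ring B phenol; 24 allyl acrylate
Product: 26 bridged ketal with ring C as enolized allyl β-keto ester, via annulated sulfone 25 (not isolated)
Conditions: LiN(SiMe3)2 (2.3 equiv), THF, −78 °C; 24 (1.3 equiv), −78 to 0 °C; then MgBr2·OEt2 (3 equiv), 0 °C to rt; aq. NH4Cl
Reagents that add atoms: none
Why: Proposed new method: LiN(SiMe3)2 removes the phenol proton and then the proton on the carbon flanked by the sulfonyl group, the ring oxygen and ring A; this carbanion adds 1,4 to 24 and the ester enolate acylates on the neighbouring methyl ester (Dieckmann, 6-exo-trig, ring C; the methoxide set free deprotonates the new β-keto ester) to give 25, in which sulfinate cannot leave by β-elimination because it sits on the carbon γ to the enolate carbon. MgBr2·OEt2 then ionizes the tertiary α-alkoxy sulfone to a cyclic oxocarbenium ion, which the ring B magnesium phenoxide captures (closure of the 1,3-dioxin ring, 6-endo-trig with respect to the C=O+ bond), so that one carbon serves first as nucleophile and then as electrophile. The closest known reaction types are the Hauser–Kraus and Staunton–Weinreb annulations of stabilized benzylic carbanions with acrylates and the Lewis acid displacement of 2-sulfonyl cyclic ethers by oxygen nucleophiles; their union in one flask on a sulfonyl phthalan is not known. The only new stereocentre, the ketal carbon, is fixed by the bridge: the phenol oxygen sits on ring B ortho to the quaternary carbon and can reach the cation from one face only, whatever the configuration of the sulfone. The step needs C-deprotonation at the sulfonyl carbon (the phenol is parked as its lithium salt and no enolizable ketone is present), 1,4- over 1,2-addition (soft sulfonyl carbanion) and capture of the cation by oxygen in preference to loss of a ring C proton; that loss could aromatize ring C only by forcing the ether bridge into a strained naphtho[1,8-bc]furan, and no strong base is left to drive it.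

Step 19
Reactants: 26 bridged ketal with ring C as enolized allyl β-keto ester
Product: 27 ring C enone
Conditions: Pd(OAc)2 (10 mol%), Ph2PCH2CH2PPh2 (10 mol%), MeCN, 80 °C
Reagents that add atoms: none
Why: Tsuji decarboxylative dehydrogenation: zerovalent palladium ionizes the allyl ester, CO2 is lost, and the palladium enolate undergoes β-hydride elimination (favoured in a nitrile solvent) to the enone, the allyl group leaving as propene.

Step 20
Reactants: 27 ring C enone
Product: 28 tris-silyl ether of the target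
Conditions: tBuOOH (3 equiv), 1,8-diazabicyclo[5.4.0]undec-7-ene (1.5 equiv), CH2Cl2, 0 °C
Reagents that add atoms: tert-butyl hydroperoxide, CC(C)(C)OO
Why: Weitz–Scheffer epoxidation; the peroxide anion should add to the enone β-carbon on the face opposite the axial aryloxy oxygen of the ketal carbon (the face not covered by ring B) and the enolate closes the oxirane, which sets both epoxide carbons cis to the five-membered ether oxygen.

Step 21
Reactants: 28 tris-silyl ether of the target
Product: 29 target CNP0289684.3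
Conditions: HF·pyridine, pyridine, THF, 0 °C to rt
Reagents that add atoms: none
Why: Fluoride-driven cleavage of the three silyl ethers (Si–F bond formation) under buffered, non-basic conditions should leave both epoxides, the ketal and the base-sensitive epoxy ketone intact.

**Compound list**

1 | dimethyl 3-hydroxyphthalate | COC(=O)c1cccc(O)c1C(=O)OC | starting material
2 | dimethyl 6-bromo-3-hydroxyphthalate | COC(=O)c1c(Br)ccc(O)c1C(=O)OC | intermediate
3 | dimethyl 6-bromo-4-chloro-3-hydroxyphthalate | COC(=O)c1c(Br)cc(Cl)c(O)c1C(=O)OC | intermediate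
4 | dimethyl 6-bromo-3-(tert-butyldimethylsilyloxy)-4-chlorophthalate | COC(=O)c1c(Br)cc(Cl)c(O[Si](C)(C)C(C)(C)C)c1C(=O)OC | intermediate
5 | 5,8-dimethoxy-3,4-dihydronaphthalen-1(2H)-one | COc1ccc(OC)c2c1CCCC2=O | starting material
6 | 5,8-dihydroxy-3,4-dihydronaphthalen-1(2H)-one | Oc1ccc(O)c2c1CCCC2=O | intermediate
7 | 8-hydroxy-5-(4-methoxybenzyloxy)-3,4-dihydronaphthalen-1(2H)-one | O=C1CCCc2c(OCc3ccc(OC)cc3)ccc(O)c12 | intermediate
8 | 7-chloro-8-hydroxy-5-(4-methoxybenzyloxy)-3,4-dihydronaphthalen-1(2H)-one | O=C1CCCc2c(OCc3ccc(OC)cc3)cc(Cl)c(O)c12 | intermediate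
9 | 8-(tert-butyldimethylsilyloxy)-7-chloro-5-(4-methoxybenzyloxy)-3,4-dihydronaphthalen-1(2H)-one | O=C1CCCc2c(OCc3ccc(OC)cc3)cc(Cl)c(O[Si](C)(C)C(C)(C)C)c12 | intermediate
10 | 8-(tert-butyldimethylsilyloxy)-7-chloro-5-(4-methoxybenzyloxy)naphthalen-1(4H)-one (keto tautomer of 11) | O=C1C=CCc2c(OCc3ccc(OC)cc3)cc(Cl)c(O[Si](C)(C)C(C)(C)C)c12 | intermediate (not isolated)
11 | 8-(tert-butyldimethylsilyloxy)-7-chloro-5-(4-methoxybenzyloxy)naphthalen-1-ol | Oc1cccc2c(OCc3ccc(OC)cc3)cc(Cl)c(O[Si](C)(C)C(C)(C)C)c12 | intermediate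
12 | 8-(tert-butyldimethylsilyloxy)-7-chloro-4-methoxy-5-(4-methoxybenzyloxy)naphthalen-1-ol | COc1ccc(O)c2c(O[Si](C)(C)C(C)(C)C)c(Cl)cc(OCc3ccc(OC)cc3)c12 | intermediate (not isolated)
13 | 8-(tert-butyldimethylsilyloxy)-7-chloro-4,4-dimethoxy-5-(4-methoxybenzyloxy)naphthalen-1(4H)-one | O=C1C=CC(OC)(OC)c2c(OCc3ccc(OC)cc3)cc(Cl)c(O[Si](C)(C)C(C)(C)C)c12 | intermediate
14 | (1R)-8-(tert-butyldimethylsilyloxy)-7-chloro-4,4-dimethoxy-5-(4-methoxybenzyloxy)-1,4-dihydronaphthalen-1-ol | COC1(OC)C=C[C@@H](O)c2c(O[Si](C)(C)C(C)(C)C)c(Cl)cc(OCc3ccc(OC)cc3)c21 | intermediate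
15 | (1R)-1,8-bis(tert-butyldimethylsilyloxy)-7-chloro-4,4-dimethoxy-5-(4-methoxybenzyloxy)-1,4-dihydronaphthalene | COC1(OC)C=C[C@@H](O[Si](C)(C)C(C)(C)C)c2c(O[Si](C)(C)C(C)(C)C)c(Cl)cc(OCc3ccc(OC)cc3)c21 | intermediate
16 | 2,3-epoxide of 15, oxirane trans to the 1-silyloxy group, carbinol carbon unchanged | COC1(OC)[C@@H]2O[C@@H]2[C@@H](O[Si](C)(C)C(C)(C)C)c2c(O[Si](C)(C)C(C)(C)C)c(Cl)cc(OCc3ccc(OC)cc3)c21 | intermediate
17 | ring D epoxy ketone: 4,5-bis(tert-butyldimethylsilyloxy)-6-chloro-2,3-epoxy-8-(4-methoxybenzyloxy)-3,4-dihydronaphthalen-1(2H)-one, oxirane trans to the 4-silyloxy group | O=C1[C@@H]2O[C@@H]2[C@@H](O[Si](C)(C)C(C)(C)C)c2c(O[Si](C)(C)C(C)(C)C)c(Cl)cc(OCc3ccc(OC)cc3)c21 | intermediate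
18 | arylmagnesium chloride from 4 (magnesium in place of bromine) | COC(=O)c1c([Mg]Cl)cc(Cl)c(O[Si](C)(C)C(C)(C)C)c1C(=O)OC | intermediate (not isolated)
19 | chloromagnesium tertiary alkoxide: ring A diester bonded to the former ketone carbon of 17, aryl trans and O cis to the epoxide | COC(=O)c1c(O[Si](C)(C)C(C)(C)C)c(Cl)cc(c1C(=O)OC)[C@]1(O[Mg]Cl)c2c(OCc3ccc(OC)cc3)cc(Cl)c(O[Si](C)(C)C(C)(C)C)c2[C@H](O[Si](C)(C)C(C)(C)C)[C@H]2O[C@H]21 | intermediate (not isolated)
20 | spiro lactone (phthalide of ring A spiro-fused at the quaternary carbon of ring D; ring A with CO2Me, OTBS, Cl; ring B with OPMB, Cl, OTBS; lactone oxygen cis to the epoxide, carbinol OTBS trans) | COC(=O)c1c(O[Si](C)(C)C(C)(C)C)c(Cl)cc2c1C(=O)O[C@]21c3c(OCc4ccc(OC)cc4)cc(Cl)c(O[Si](C)(C)C(C)(C)C)c3[C@H](O[Si](C)(C)C(C)(C)C)[C@H]3O[C@H]31 | intermediate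
21 | lactol from 20 (lactone C=O reduced to CH–OH, epimer mixture at that carbon) | COC(=O)c1c(O[Si](C)(C)C(C)(C)C)c(Cl)cc2c1C(O)O[C@]21c3c(OCc4ccc(OC)cc4)cc(Cl)c(O[Si](C)(C)C(C)(C)C)c3[C@H](O[Si](C)(C)C(C)(C)C)[C@H]3O[C@H]31 | intermediate
22 | cyclic α-(phenylsulfonyl) benzylic ether (lactol OH replaced by SO2Ph), ring B oxygen as PMB ether | COC(=O)c1c(O[Si](C)(C)C(C)(C)C)c(Cl)cc2c1[C@H](S(=O)(=O)c1ccccc1)O[C@]21c3c(OCc4ccc(OC)cc4)cc(Cl)c(O[Si](C)(C)C(C)(C)C)c3[C@H](O[Si](C)(C)C(C)(C)C)[C@H]3O[C@H]31 | intermediate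
23 | cyclic α-(phenylsulfonyl) benzylic ether with ring A methyl ester and free ring B phenol (key-step precursor) | COC(=O)c1c(O[Si](C)(C)C(C)(C)C)c(Cl)cc2c1[C@H](S(=O)(=O)c1ccccc1)O[C@]21c3c(O)cc(Cl)c(O[Si](C)(C)C(C)(C)C)c3[C@H](O[Si](C)(C)C(C)(C)C)[C@H]3O[C@H]31 | intermediate
24 | allyl acrylate | C=CC(=O)OCC=C | starting material
25 | annulated sulfone: ring C closed as enolized allyl β-keto ester, former sulfonyl carbon now quaternary (SO2Ph, ring oxygen, ring A, ring C CH2), ring B phenol free | C=CCOC(=O)C1=C(O)c2c(O[Si](C)(C)C(C)(C)C)c(Cl)cc3c2[C@](C1)(S(=O)(=O)c1ccccc1)O[C@]31c2c(O)cc(Cl)c(O[Si](C)(C)C(C)(C)C)c2[C@H](O[Si](C)(C)C(C)(C)C)[C@H]2O[C@H]21 | intermediate (not isolated)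
26 | bridged ketal with ring C as enolized allyl β-keto ester (key-step product) | C=CCOC(=O)C1=C(O)c2c(O[Si](C)(C)C(C)(C)C)c(Cl)cc3c2[C@@]2(Oc4cc(Cl)c(O[Si](C)(C)C(C)(C)C)c5c4[C@]3(O2)[C@@H]2O[C@@H]2[C@H]5O[Si](C)(C)C(C)(C)C)C1 | intermediate
27 | ring C enone (C=C between the ketone and the ketal carbon), three TBS ethers | O=C1c2c(O[Si](C)(C)C(C)(C)C)c(Cl)cc3c2[C@@]2(Oc4cc(Cl)c(O[Si](C)(C)C(C)(C)C)c5c4[C@]3(O2)[C@@H]2O[C@@H]2[C@H]5O[Si](C)(C)C(C)(C)C)C=C1 | intermediate
28 | tris(tert-butyldimethylsilyl) ether of the target (both phenols and the carbinol) | O=C1c2c(O[Si](C)(C)C(C)(C)C)c(Cl)cc3c2[C@@]2(Oc4cc(Cl)c(O[Si](C)(C)C(C)(C)C)c5c4[C@]3(O2)[C@@H]2O[C@@H]2[C@H]5O[Si](C)(C)C(C)(C)C)[C@@H]2O[C@H]12 | intermediate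
29 | CNP0289684.3 | O=C1c2c(O)c(Cl)cc3c2[C@@]2(Oc4cc(Cl)c(O)c5c4[C@]3(O2)[C@@H]2O[C@@H]2[C@H]5O)[C@@H]2O[C@H]12 | target

**Totals**

Total step count: 21. Longest linear sequence: 18 steps (from 5 through steps 4–13 and 14–21).

**Steps most likely to fail**

1. Step 18 (key step). After ionization of the sulfone, loss of a ring C proton and aromatization may outrun capture of the cation by the phenoxide, or the dianion may add sluggishly to the acrylate. The fallback uses three known reactions and closes the ketal before ring C exists, so that aromatization has no driving force. It sets out from 22, whose phenol is still a PMB ether. LiN(SiMe3)2 in THF at −78 °C and 24, with an acetic acid quench at −78 °C before the Dieckmann closure sets in, should give the Michael adduct, allyl 3-(1-phenylsulfonylphthalan-1-yl)propanoate F1 (conjugate addition of a lithiated 2-sulfonyl cyclic ether). DDQ in buffered CH2Cl2 then frees the phenol of this sulfonyl ester F2. MgBr2·OEt2 with NaHCO3 in CH2Cl2 displaces sulfinate by the phenol and gives the bridged ketal propanoate F3. LiN(SiMe3)2 in THF from −78 to 0 °C then closes ring C by a plain Dieckmann condensation, and the route is rejoined at 26.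

2. Step 14. The ester-bearing arylmagnesium reagent may attack ester groups during the bromine–magnesium exchange before it meets the hindered ketone. The fallback changes the halide and the mode of metalation. It sets out from 1: N-iodosuccinimide in MeCN should give dimethyl 3-hydroxy-6-iodophthalate F4, SO2Cl2 the chloro iodo phenol F5, and TBSCl with imidazole the silyl ether F6. The iodine–magnesium exchange of F6 with iPrMgCl is fast even at −78 °C, so it can be run with 17 and LaCl3·2LiCl already in the flask (Barbier mode) and the arylmagnesium 18 never accumulates. Addition and lactonization through 19 then return to the route at 20.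

3. Step 19. Protonation or allylation of the palladium enolate may outrun β-hydride elimination. The fallback separates decarboxylation from dehydrogenation and sets out from 26. Pd(PPh3)4 (cat.) with HCO2H and Et3N in THF (decarboxylation with hydrogenolysis of the allyl ester) should give the saturated ring C ketone F7. TMSOTf with Et3N in CH2Cl2 gives its trimethylsilyl enol ether F8, and Pd(OAc)2 in MeCN (Saegusa–Ito oxidation) returns to the route at 27.

Further compounds
F1 | step 18 | Michael adduct: 22 with CH2CH2CO2allyl in place of H on the sulfonyl carbon (PMB ether) | COC(=O)c1c(O[Si](C)(C)C(C)(C)C)c(Cl)cc2c1[C@](CCC(=O)OCC=C)(S(=O)(=O)c1ccccc1)O[C@]21c3c(OCc4ccc(OC)cc4)cc(Cl)c(O[Si](C)(C)C(C)(C)C)c3[C@H](O[Si](C)(C)C(C)(C)C)[C@H]3O[C@H]31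
F2 | step 18 | phenol from F1 (PMB removed) | COC(=O)c1c(O[Si](C)(C)C(C)(C)C)c(Cl)cc2c1[C@](CCC(=O)OCC=C)(S(=O)(=O)c1ccccc1)O[C@]21c3c(O)cc(Cl)c(O[Si](C)(C)C(C)(C)C)c3[C@H](O[Si](C)(C)C(C)(C)C)[C@H]3O[C@H]31
F3 | step 18 | bridged ketal with CH2CH2CO2allyl on the ketal carbon and CO2Me on ring A (ring C open) | COC(=O)c1c(O[Si](C)(C)C(C)(C)C)c(Cl)cc3c1[C@@]2(Oc4cc(Cl)c(O[Si](C)(C)C(C)(C)C)c5c4[C@]3(O2)[C@@H]2O[C@@H]2[C@H]5O[Si](C)(C)C(C)(C)C)CCC(=O)OCC=C
F4 | step 14 | dimethyl 3-hydroxy-6-iodophthalate | COC(=O)c1c(I)ccc(O)c1C(=O)OC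
F5 | step 14 | dimethyl 4-chloro-3-hydroxy-6-iodophthalate | COC(=O)c1c(I)cc(Cl)c(O)c1C(=O)OC
F6 | step 14 | dimethyl 3-(tert-butyldimethylsilyloxy)-4-chloro-6-iodophthalate | COC(=O)c1c(I)cc(Cl)c(O[Si](C)(C)C(C)(C)C)c1C(=O)OC
F7 | step 19 | saturated ring C ketone (26 without the allyl ester group) | O=C1c2c(O[Si](C)(C)C(C)(C)C)c(Cl)cc3c2[C@@]2(Oc4cc(Cl)c(O[Si](C)(C)C(C)(C)C)c5c4[C@]3(O2)[C@@H]2O[C@@H]2[C@H]5O[Si](C)(C)C(C)(C)C)CC1
F8 | step 19 | trimethylsilyl enol ether of F7 | C[Si](C)(C)OC1c2c(O[Si](C)(C)C(C)(C)C)c(Cl)cc3c2[C@@]2(Oc4cc(Cl)c(O[Si](C)(C)C(C)(C)C)c5c4[C@]3(O2)[C@@H]2O[C@@H]2[C@H]5O[Si](C)(C)C(C)(C)C)CC=1
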